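The route rests on disconnecting the aryl ether bond between the pyranone oxygen O1 and C8a of ring A. C8a is ortho to the C4 carbonyl (C4a–C4=O), so in a 2-fluoroaryl ketone it is the electrophilic β-carbon of a vinylogous acyl fluoride: the C2 alkoxide of an open-chain (S)-β-hydroxy ketone displaces fluoride and closes ring C in one operation, with C2 already set and with the ring A pattern (O5 next to C6, H at C8) fixed by the position of fluorine. The precursor comes from a chalcone by asymmetric β-borylation/oxidation; afterwards C3 is hydroxylated trans, and a tertiary allyl ether on O5 is turned into 5-OH and the C6 prenyl group by Claisen rearrangement.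

Key step: step 5

Remark: aldehyde 5 and the carbonate used in step 2 are taken as catalogue chemicals; each is otherwise one routine step from vanillin or from 2-methylbut-3-en-2-ol.

Step 1
Reactants: 1 1-fluoro-3,5-dimethoxybenzene
Product: 3 1-(2-fluoro-6-hydroxy-4-methoxyphenyl)ethan-1-one, via dimethoxy ketone 2 (not isolated)
Conditions: AcCl (1.2 equiv), AlCl3 (3 equiv), CH2Cl2, 0 °C to reflux; aqueous HCl work-up
Reagents that add atoms: acetyl chloride CC(=O)Cl
Why: Friedel–Crafts acylation should go para to one OMe and ortho to the other (the site between the two OMe groups is the hindered ortho,ortho position), and the excess AlCl3 should then cleave only the OMe that chelates the new carbonyl, so that one pot gives the chelated phenol.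

Step 2
Reactants: 3 1-(2-fluoro-6-hydroxy-4-methoxyphenyl)ethan-1-one
Product: 4 1-[2-fluoro-4-methoxy-6-(2-methylbut-3-en-2-yloxy)phenyl]ethan-1-one
Conditions: tert-butyl (2-methylbut-3-en-2-yl) carbonate (1.5 equiv), Pd(PPh3)4 (2 mol%), THF, 0 °C to rt
Reagents that add atoms: tert-butyl (2-methylbut-3-en-2-yl) carbonate CC(C)(C)OC(=O)OC(C)(C)C=C
Why: In this Tsuji–Trost O-allylation the phenoxide should attack the 1,1-dimethylallyl palladium intermediate at its more substituted terminus under kinetic control, giving the tertiary allyl ether that serves as base-stable protection of the later 5-OH and as the latent C6 prenyl group.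

Step 3
Reactants: 4 1-[2-fluoro-4-methoxy-6-(2-methylbut-3-en-2-yloxy)phenyl]ethan-1-one; 5 3-methoxy-4-(methoxymethoxy)benzaldehyde
Product: 6 (E)-1-[2-fluoro-4-methoxy-6-(2-methylbut-3-en-2-yloxy)phenyl]-3-[3-methoxy-4-(methoxymethoxy)phenyl]prop-2-en-1-one
Conditions: KOH (50% aq.), EtOH, rt
Reagents that add atoms: none
Why: In this Claisen–Schmidt condensation the methyl ketone is the only enolisable partner and dehydration of the aldol should give the conjugated E-enone, while the aryl fluoride, the MOM ether and the tertiary allyl ether tolerate hydroxide at room temperature.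

Step 4
Reactants: 6 (E)-1-[2-fluoro-4-methoxy-6-(2-methylbut-3-en-2-yloxy)phenyl]-3-[3-methoxy-4-(methoxymethoxy)phenyl]prop-2-en-1-one
Product: 8 (3S)-1-[2-fluoro-4-methoxy-6-(2-methylbut-3-en-2-yloxy)phenyl]-3-hydroxy-3-[3-methoxy-4-(methoxymethoxy)phenyl]propan-1-one, via β-boryl ketone 7 (not isolated)
Conditions: CuCl (3 mol%), NaOtBu (6 mol%), (R)-1-[(S)-2-(diphenylphosphino)ferrocenyl]ethyldicyclohexylphosphine (3 mol%), B2pin2 (1.1 equiv), MeOH (2 equiv), THF, rt; then NaBO3·4H2O, THF/H2O, rt
Reagents that add atoms: bis(pinacolato)diboron CC1(C)OB(OC1(C)C)B1OC(C)(C)C(C)(C)O1 (boryl group of 7); sodium perborate O[B-]1(O)OO[B-](O)(O)OO1.[Na+].[Na+] (hydroxyl oxygen of 8)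
Why: In this copper-catalysed asymmetric conjugate borylation the chiral bisphosphine–CuBpin species should add to one face of the E-enone and set the carbinol carbon as S (the ligand enantiomer fixes the sense, and its mirror image is available should the sense need reversing), and perborate should oxidise C–B to C–OH with retention without touching the vinyl group.

Step 5
Reactants: 8 (3S)-1-[2-fluoro-4-methoxy-6-(2-methylbut-3-en-2-yloxy)phenyl]-3-hydroxy-3-[3-methoxy-4-(methoxymethoxy)phenyl]propan-1-one
Product: 9 (2S)-7-methoxy-2-[3-methoxy-4-(methoxymethoxy)phenyl]-5-(2-methylbut-3-en-2-yloxy)-2,3-dihydro-4H-chromen-4-one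
Conditions: KN(SiMe3)2 (1.05 equiv), THF, −78 °C to 0 °C
Reagents that add atoms: none
Why: Deprotonation gives the C2 alkoxide, which should add to C8a to form a Meisenheimer complex whose charge is taken up by the ortho C4 carbonyl, and loss of fluoride rearomatises ring A (addition–elimination SNAr). The closest known reaction type is the intramolecular SNAr etherification of 2-fluoroaryl ketones and fluoroarenes by tethered alkoxides, which gives chroman-4-ones and chromans. Ring C closes as a six-membered ring by attack on a trigonal aromatic carbon, 6-endo-trig if counted along C8a=C4a–C4=O (the path that carries the charge) and 6-exo-trig against C8a=C8, favoured either way. No stereocentre is formed: the C2–O bond is not broken, so the S configuration of 8 is carried into 9. The step needs chemoselectivity for ring closure over retro-aldol cleavage and β-elimination of the aldolate, which the ortho-carbonyl activation, the fluoride nucleofuge and the low temperature are meant to secure, and site selectivity for C8a over C5, which is secured because C5 carries only a tertiary alkoxy group (a poor nucleofuge, and no phenoxide that would deactivate the ring).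

Step 6
Reactants: 9 (2S)-7-methoxy-2-[3-methoxy-4-(methoxymethoxy)phenyl]-5-(2-methylbut-3-en-2-yloxy)-2,3-dihydro-4H-chromen-4-one
Product: 11 (2R,3R)-3-hydroxy-7-methoxy-2-[3-methoxy-4-(methoxymethoxy)phenyl]-5-(2-methylbut-3-en-2-yloxy)-2,3-dihydro-4H-chromen-4-one, via potassium enolate 10 (not isolated)
Conditions: KN(SiMe3)2 (1.1 equiv), THF, −78 °C; 3-phenyl-2-(phenylsulfonyl)oxaziridine (1.3 equiv), −78 °C; AcOH quench at −78 °C
Reagents that add atoms: 3-phenyl-2-(phenylsulfonyl)oxaziridine O=S(=O)(c1ccccc1)N1OC1c1ccccc1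
Why: In this Davis enolate hydroxylation the enolate can form only towards C3, and the oxaziridine should deliver oxygen to the face of C3 anti to the pseudo-equatorial C2 aryl group, giving the 2,3-trans (2R,3R) ketol, while the vinyl group and the electron-rich rings are inert to the oxaziridine at −78 °C.

Step 7
Reactants: 11 (2R,3R)-3-hydroxy-7-methoxy-2-[3-methoxy-4-(methoxymethoxy)phenyl]-5-(2-methylbut-3-en-2-yloxy)-2,3-dihydro-4H-chromen-4-one
Product: 13 (2R,3R)-3,5-dihydroxy-7-methoxy-2-[3-methoxy-4-(methoxymethoxy)phenyl]-6-(3-methylbut-2-en-1-yl)-2,3-dihydro-4H-chromen-4-one, via ortho-dienone 12 (not isolated)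
Conditions: toluene, 110 °C (sealed tube)
Reagents that add atoms: none
Why: In this aromatic Claisen rearrangement the [3,3] shift of the tertiary allyl aryl ether can end productively only at C6, the one free ortho position of O5 (C4a is blocked), and tautomerisation of dienone 12 should give the 6-prenyl-5-hydroxy pattern with the new phenol hydrogen-bonded to C4=O and no stereocentre touched.

Step 8
Reactants: 13 (2R,3R)-3,5-dihydroxy-7-methoxy-2-[3-methoxy-4-(methoxymethoxy)phenyl]-6-(3-methylbut-2-en-1-yl)-2,3-dihydro-4H-chromen-4-one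
Product: 14 (2R,3R)-3,5-dihydroxy-2-(4-hydroxy-3-methoxyphenyl)-7-methoxy-6-(3-methylbut-2-en-1-yl)-2,3-dihydro-4H-chromen-4-one
Conditions: HCl (1.25 M in MeOH), rt to 40 °C
Reagents that add atoms: none
Why: Acid-catalysed acetal exchange should remove the MOM ether under conditions mild enough that the C6 prenyl group does not cyclise onto the hydrogen-bonded 5-OH, and the absence of base avoids ring opening at C2 through a quinone methide, so the trans ketol should keep its configuration.

Compound list
1 | 1-fluoro-3,5-dimethoxybenzene | COc1cc(F)cc(OC)c1 | starting material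
2 | 1-(2-fluoro-4,6-dimethoxyphenyl)ethan-1-one | CC(=O)c1c(F)cc(OC)cc1OC | intermediate
3 | 1-(2-fluoro-6-hydroxy-4-methoxyphenyl)ethan-1-one | CC(=O)c1c(O)cc(OC)cc1F | intermediate
4 | 1-[2-fluoro-4-methoxy-6-(2-methylbut-3-en-2-yloxy)phenyl]ethan-1-one | CC(=O)c1c(F)cc(OC)cc1OC(C)(C)C=C | intermediate
5 | 3-methoxy-4-(methoxymethoxy)benzaldehyde | COCOc1ccc(C=O)cc1OC | starting material
6 | (E)-1-[2-fluoro-4-methoxy-6-(2-methylbut-3-en-2-yloxy)phenyl]-3-[3-methoxy-4-(methoxymethoxy)phenyl]prop-2-en-1-one | O=C(/C=C/c1ccc(OCOC)c(OC)c1)c1c(F)cc(OC)cc1OC(C)(C)C=C | intermediate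
7 | (3S)-1-[2-fluoro-4-methoxy-6-(2-methylbut-3-en-2-yloxy)phenyl]-3-[3-methoxy-4-(methoxymethoxy)phenyl]-3-(4,4,5,5-tetramethyl-1,3,2-dioxaborolan-2-yl)propan-1-one | O=C(C[C@H](B1OC(C)(C)C(C)(C)O1)c1ccc(OCOC)c(OC)c1)c1c(F)cc(OC)cc1OC(C)(C)C=C | intermediate
8 | (3S)-1-[2-fluoro-4-methoxy-6-(2-methylbut-3-en-2-yloxy)phenyl]-3-hydroxy-3-[3-methoxy-4-(methoxymethoxy)phenyl]propan-1-one | O=C(C[C@H](O)c1ccc(OCOC)c(OC)c1)c1c(F)cc(OC)cc1OC(C)(C)C=C | intermediate
9 | (2S)-7-methoxy-2-[3-methoxy-4-(methoxymethoxy)phenyl]-5-(2-methylbut-3-en-2-yloxy)-2,3-dihydro-4H-chromen-4-one | COc1cc([C@H]2Oc3cc(OC)cc(OC(C)(C)C=C)c3C(=O)C2)ccc1OCOC | intermediate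
10 | potassium (2S)-7-methoxy-2-[3-methoxy-4-(methoxymethoxy)phenyl]-5-(2-methylbut-3-en-2-yloxy)-2H-chromen-4-olate | COc1cc([C@H]2Oc3cc(OC)cc(OC(C)(C)C=C)c3C([O-])=C2)ccc1OCOC.[K+] | intermediate
11 | (2R,3R)-3-hydroxy-7-methoxy-2-[3-methoxy-4-(methoxymethoxy)phenyl]-5-(2-methylbut-3-en-2-yloxy)-2,3-dihydro-4H-chromen-4-one | COc1cc([C@H]2Oc3cc(OC)cc(OC(C)(C)C=C)c3C(=O)[C@@H]2O)ccc1OCOC | intermediate
12 | (2R,3R)-3-hydroxy-7-methoxy-2-[3-methoxy-4-(methoxymethoxy)phenyl]-6-(3-methylbut-2-en-1-yl)-2,3-dihydro-4H-chromene-4,5(6H)-dione (C6 epimers) | COc1cc([C@H]2OC3=C(C(=O)[C@@H]2O)C(=O)C(CC=C(C)C)C(OC)=C3)ccc1OCOC | intermediate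
13 | (2R,3R)-3,5-dihydroxy-7-methoxy-2-[3-methoxy-4-(methoxymethoxy)phenyl]-6-(3-methylbut-2-en-1-yl)-2,3-dihydro-4H-chromen-4-one | COc1cc([C@H]2Oc3cc(OC)c(CC=C(C)C)c(O)c3C(=O)[C@@H]2O)ccc1OCOC | intermediate
14 | (2R,3R)-3,5-dihydroxy-2-(4-hydroxy-3-methoxyphenyl)-7-methoxy-6-(3-methylbut-2-en-1-yl)-2,3-dihydro-4H-chromen-4-one | COc1cc([C@H]2Oc3cc(OC)c(CC=C(C)C)c(O)c3C(=O)[C@@H]2O)ccc1O | target

Total step count: 8. Longest linear sequence: 8 steps (1 → 3 → 4 → 6 → 8 → 9 → 11 → 13 → 14); aldehyde 5 enters in step 3.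

Steps most likely to fail

Step 5 (key step). The potassium aldolate may fragment by retro-aldol cleavage (with loss of enantiopurity if the fragments recombine) or lose water by β-elimination faster than it closes the ring. The fallback sets out from 8 and removes the carbonyl that makes fragmentation possible. Reduction with NaBH4 (MeOH, 0 °C) should give the 1,3-diol F1 as a mixture of epimers at the new carbinol. The ring B carbinol alkoxide then displaces fluoride without carbonyl activation (KOtBu, DMSO, 40 °C; the other alkoxide cannot reach C–F through a ring of reasonable size) to give the flavan-4-ol F2. Oxidation of the benzylic alcohol with MnO2 (CH2Cl2, rt) comes back to 9.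

Step 6. The enolate may open ring C by β-elimination of the ring A aryloxide, which would erase the C2 configuration, or the oxidant may approach the wrong face. The fallback sets out from 9 and avoids a free enolate. Soft enolisation (Me3SiOTf, Et3N, CH2Cl2, 0 °C) should give the trimethylsilyl enol ether F3. Rubottom oxidation with dimethyldioxirane (acetone, −40 °C; the monosubstituted vinyl group reacts far more slowly than the enol ether) should give, after silyl shift in the silyloxy epoxide, the 3-O-trimethylsilyl ether F4. Citric acid in MeOH then comes back to 11.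

Step 2. The phenoxide may attack the unsubstituted terminus of the allylpalladium intermediate, or the branched ether may isomerise to the linear prenyl ether, which would give the wrong Claisen product later. The fallback sets out from 3 and builds the tertiary ether without an allyl metal species. O-Alkylation with 3-chloro-3-methylbut-1-yne (DBU, CuCl2 cat., MeCN, 0 °C) should give the propargyl ether F5, and semihydrogenation (H2, Pd/CaCO3 poisoned with Pb(OAc)2, quinoline, EtOAc) comes back to 4.

Further compounds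
F1 | step 5 | (3S)-1-[2-fluoro-4-methoxy-6-(2-methylbut-3-en-2-yloxy)phenyl]-3-[3-methoxy-4-(methoxymethoxy)phenyl]propane-1,3-diol (C1 epimers) | OC(C[C@H](O)c1ccc(OCOC)c(OC)c1)c1c(F)cc(OC)cc1OC(C)(C)C=C
F2 | step 5 | (2S)-7-methoxy-2-[3-methoxy-4-(methoxymethoxy)phenyl]-5-(2-methylbut-3-en-2-yloxy)-3,4-dihydro-2H-chromen-4-ol (C4 epimers) | COc1cc([C@H]2Oc3cc(OC)cc(OC(C)(C)C=C)c3C(O)C2)ccc1OCOC
F3 | step 6 | trimethyl{[(2S)-7-methoxy-2-[3-methoxy-4-(methoxymethoxy)phenyl]-5-(2-methylbut-3-en-2-yloxy)-2H-chromen-4-yl]oxy}silane | COc1cc([C@H]2Oc3cc(OC)cc(OC(C)(C)C=C)c3C(O[Si](C)(C)C)=C2)ccc1OCOC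
F4 | step 6 | (2R,3R)-7-methoxy-2-[3-methoxy-4-(methoxymethoxy)phenyl]-5-(2-methylbut-3-en-2-yloxy)-3-(trimethylsilyloxy)-2,3-dihydro-4H-chromen-4-one | COc1cc([C@H]2Oc3cc(OC)cc(OC(C)(C)C=C)c3C(=O)[C@@H]2O[Si](C)(C)C)ccc1OCOC
F5 | step 2 | 1-[2-fluoro-4-methoxy-6-(2-methylbut-3-yn-2-yloxy)phenyl]ethan-1-one | CC(=O)c1c(F)cc(OC)cc1OC(C)(C)C#C
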